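**Retrosynthetic overview**
1. Feature: in ring A the ring oxygen O1 sits on C8a and the C4 ketone on the neighbouring C4a; this ortho oxygen/acyl pair is read as the two carbons of a C4a≡C8a aryne.
2. Key disconnection: O1–C8a and C4–C4a are cut in one operation, giving the ring A ortho-silylaryl triflate 12 and the C2–C3–C4 unit as β-silyloxy ester 17, which already carries ring B and the (S) centre at C2.
3. 12 comes from 3,5-dimethoxyphenol by two carbamate-directed ortho-metalations on one N-silyl-masked carbamate (SiMe3 on the future C4a, prenyl on C8) and carbamate-to-triflate exchange; 17 comes from 4'-hydroxyacetophenone by MOM protection, Claisen condensation, asymmetric transfer hydrogenation (sets C2) and O-silylation.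
4. Ring order: rings A and B come from the starting materials; ring C is the only ring built (step 9); BCl3 then frees 5-OH (chelation to C4=O) and 4'-OH.

Key step: step 9

Assumption: flavanone numbering (O1, C2, C3, C4, C4a, C5 to C8, C8a; ring B on C2) is used for the target and for the aryne carbons, and "prenyl" means 3-methylbut-2-enyl.

**Route**

Step 1
Reactants: 1 3,5-dimethoxyphenol
Product: 2 3,5-dimethoxyphenyl N-(propan-2-yl)carbamate
Conditions: i-PrNCO (1.3 equiv), Et3N (0.2 equiv), CH2Cl2, rt
Reagents that add atoms: isopropyl isocyanate, CC(C)N=C=O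
Why: Amine-catalysed addition of the phenol O–H across the isocyanate gives a secondary aryl carbamate, a strong directing group for ortho-lithiation that can later be removed under mild base.

Step 2
Reactants: 2 3,5-dimethoxyphenyl N-(propan-2-yl)carbamate
Product: 5 3,5-dimethoxy-2-(trimethylsilyl)phenyl N-(propan-2-yl)-N-(trimethylsilyl)carbamate, via N-silyl carbamate 3 (not isolated), via aryllithium 4 (not isolated)
Conditions: TMSOTf (1.1 equiv), TMEDA (1.1 equiv), Et2O, 0 °C to rt; then TMEDA (2 equiv), n-BuLi (2.1 equiv), −78 °C; TMSCl (1.5 equiv), −78 °C to rt; no aqueous work-up: Et2O solution filtered from LiCl under argon, volatiles (including excess TMSCl) removed in vacuo, crude 5 kept dry and used at once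
Reagents that add atoms: trimethylsilyl trifluoromethanesulfonate, C[Si](C)(C)OS(=O)(=O)C(F)(F)F; chlorotrimethylsilane, C[Si](C)(C)Cl
Why: Directed ortho-metalation in which in situ N-silylation masks the N–H, the carbamate carbonyl guides n-BuLi to the C–H flanked by carbamate and methoxy (favoured over the C–H between the two methoxy groups) and TMSCl traps the aryllithium, while the anhydrous isolation keeps the N–Si bond in place and strips off excess TMSCl, so that 5 can be metalated again without a second masking operation.

Step 3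
Reactants: 5 3,5-dimethoxy-2-(trimethylsilyl)phenyl N-(propan-2-yl)-N-(trimethylsilyl)carbamate; 6 prenyl bromide (1-bromo-3-methylbut-2-ene)
Product: 10 3,5-dimethoxy-2-(3-methylbut-2-enyl)-6-(trimethylsilyl)phenyl N-(propan-2-yl)carbamate, via aryllithium 7 (not isolated), via arylcopper 8 (not isolated), via N-silyl prenyl carbamate 9 (not isolated)
Conditions: crude 5, TMEDA (1.3 equiv), n-BuLi (1.3 equiv), Et2O, −78 °C; CuBr·SMe2 (1.3 equiv), −78 to −40 °C; 6 (1.6 equiv), −78 °C to rt; sat. aq. NH4Cl
Reagents that add atoms: prenyl bromide (compound 6), CC(C)=CCBr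
Why: A second directed ortho-metalation of the still N-silylated carbamate at the only C–H left beside it, transmetalation to the arylcopper and SN2 allylation at the unhindered CH2 end of prenyl bromide should give the 3-methylbut-2-enyl arene, the neutral aqueous work-up then hydrolyses only the N–Si bond, and because silicon is installed first no alkyllithium ever meets the benzylic-allylic CH2 of a prenyl group.

Step 4
Reactants: 10 3,5-dimethoxy-2-(3-methylbut-2-enyl)-6-(trimethylsilyl)phenyl N-(propan-2-yl)carbamate
Product: 12 3,5-dimethoxy-2-(3-methylbut-2-enyl)-6-(trimethylsilyl)phenyl trifluoromethanesulfonate, via phenol 11 (not isolated)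
Conditions: DBU (1.5 equiv), Et2NH (1.2 equiv), MeCN, 40 °C; then PhNTf2 (1.5 equiv), rt
Reagents that add atoms: N-phenylbis(trifluoromethanesulfonimide), O=S(=O)(N(c1ccccc1)S(=O)(=O)C(F)(F)F)C(F)(F)F
Why: E1cB cleavage of the secondary carbamate (the isocyanate is captured by Et2NH as a urea) frees the phenoxide, which PhNTf2 sulfonylates in the same pot, a known one-pot route to ortho-silylaryl triflates that avoids isolating the acid-sensitive silyl phenol.

Step 5
Reactants: 13 4'-hydroxyacetophenone
Product: 14 1-[4-(methoxymethoxy)phenyl]ethanone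
Conditions: NaH (1.1 equiv), DMF, 0 °C; MOMCl (1.2 equiv), 0 °C to rt
Reagents that add atoms: chloromethyl methyl ether, COCCl
Why: Williamson-type O-alkylation of the phenoxide gives an acetal that should withstand base, hydride transfer, fluoride and carbanions and is removed by BCl3 in the last step.

Step 6
Reactants: 14 1-[4-(methoxymethoxy)phenyl]ethanone
Product: 15 methyl 3-[4-(methoxymethoxy)phenyl]-3-oxopropanoate
Conditions: NaH (2.5 equiv), (MeO)2CO (4 equiv), THF, reflux; then AcOH, 0 °C
Reagents that add atoms: dimethyl carbonate, COC(=O)OC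
Why: Crossed Claisen condensation in which the ketone enolate is acylated by dimethyl carbonate and deprotonation of the β-keto ester by the second equivalent of NaH drives the equilibrium.

Step 7
Reactants: 15 methyl 3-[4-(methoxymethoxy)phenyl]-3-oxopropanoate
Product: 16 methyl (3S)-3-hydroxy-3-[4-(methoxymethoxy)phenyl]propanoate
Conditions: RuCl(p-cymene)[(S,S)-TsDPEN] (1 mol%), HCO2H/Et3N (5:2), EtOAc, 35 °C
Reagents that add atoms: none
Why: Noyori–Ikariya asymmetric transfer hydrogenation of an aryl ketone, in which the (S,S)-diamine ligand places the aryl group beside the η6-arene and delivers hydride to the face that gives the (S)-carbinol, the future C2, under buffered conditions that should spare the MOM acetal.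

Step 8
Reactants: 16 methyl (3S)-3-hydroxy-3-[4-(methoxymethoxy)phenyl]propanoate
Product: 17 methyl (3S)-3-[4-(methoxymethoxy)phenyl]-3-(trimethylsilyloxy)propanoate
Conditions: HMDS (0.7 equiv), TMSCl (0.05 equiv), CH2Cl2, rt; evaporation, filtration through neutral alumina
Reagents that add atoms: hexamethyldisilazane, C[Si](C)(C)N[Si](C)(C)C
Why: O-Silylation with HMDS gives only ammonia as by-product and replaces the O–H by a fluoride-labile O–Si bond, so that the alkoxide needed in step 9 can be released without any proton source and the configuration at the carbinol carbon is untouched.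

Step 9
Reactants: 12 3,5-dimethoxy-2-(3-methylbut-2-enyl)-6-(trimethylsilyl)phenyl trifluoromethanesulfonate; 17 methyl (3S)-3-[4-(methoxymethoxy)phenyl]-3-(trimethylsilyloxy)propanoate
Product: 21 (2S)-5,7-dimethoxy-2-[4-(methoxymethoxy)phenyl]-8-(3-methylbut-2-enyl)chroman-4-one, via aryne 18 (not isolated), via cesium alkoxide 19 (not isolated), via aryl anion 20 (not isolated)
Conditions: 12 (1.5 equiv), 17 (1.0 equiv), CsF (3 equiv), THF, 50 °C, exclusion of moisture
Reagents that add atoms: none
Why: Proposed new method: fluoride removes the trimethylsilyl groups of both partners, so that 12 loses triflate to give aryne 18 and 17 gives the proton-free alkoxide 19, which adds to C8a; the aryl anion 20 thus placed on C4a attacks the ester carbonyl and expels methoxide (taken up by silicon as MeOSiMe3), the closest known reaction being the aryne annulation of salicylate esters to xanthones (O-arylation, then acyl capture by the aryl anion), which has not been shown for an aliphatic β-oxy ester. Ring C closes by a 6-exo-trig acyl substitution that forms C4–C4a after O1–C8a. No stereocentre is formed, since C2 comes from 16 and its C–O bond is never broken, so the (S) configuration is carried through with retention. The step needs oxygen to go to C8a and not to C4a, which the C5 methoxy group beside the triple bond should secure by polarising the aryne so that nucleophiles attack the distal carbon and the charge develops next to the oxygen substituent, as in 3-methoxybenzyne and 3,5-dimethoxybenzyne, against the steric bias of the C8 prenyl group. It also needs acylation to outrun protonation of the C4a anion and capture of the alkoxide to outrun retro-aldol cleavage, which is why the alcohol enters as its silyl ether in THF (no O–H present) and why sparingly soluble CsF is used to release aryne and alkoxide slowly and together.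

Step 10
Reactants: 21 (2S)-5,7-dimethoxy-2-[4-(methoxymethoxy)phenyl]-8-(3-methylbut-2-enyl)chroman-4-one
Product: 22 Mundulea flavanone B, (2S)-5-hydroxy-2-(4-hydroxyphenyl)-7-methoxy-8-(3-methylbut-2-enyl)chroman-4-one
Conditions: BCl3 (1 M in CH2Cl2, 4 equiv), CH2Cl2, −78 to −10 °C; then aq. NaHCO3, 0 °C
Reagents that add atoms: none
Why: Chelation-controlled Lewis acid dealkylation in which BCl3 bound between the C4 carbonyl and the peri C5 methoxy oxygen delivers chloride to that methyl group only, the C7 methyl ether stays, the same reagent cleaves the aryl methoxymethyl acetal (its fragments are hydrolysed on work-up), and low temperature should keep the prenyl alkene and the C2–O1 bond intact.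

**Compound list**

1 | 3,5-dimethoxyphenol | COc1cc(O)cc(OC)c1 | starting material
2 | 3,5-dimethoxyphenyl N-(propan-2-yl)carbamate | COc1cc(OC)cc(OC(=O)NC(C)C)c1 | intermediate
3 | 3,5-dimethoxyphenyl N-(propan-2-yl)-N-(trimethylsilyl)carbamate (in flask, step 2) | COc1cc(OC)cc(OC(=O)N(C(C)C)[Si](C)(C)C)c1 | intermediate
4 | [2-{[N-(propan-2-yl)-N-(trimethylsilyl)carbamoyl]oxy}-4,6-dimethoxyphenyl]lithium (in flask, step 2) | [Li]c1c(OC)cc(OC)cc1OC(=O)N(C(C)C)[Si](C)(C)C | intermediate
5 | 3,5-dimethoxy-2-(trimethylsilyl)phenyl N-(propan-2-yl)-N-(trimethylsilyl)carbamate (moisture-sensitive, carried crude from step 2 into step 3) | COc1cc(OC)c([Si](C)(C)C)c(OC(=O)N(C(C)C)[Si](C)(C)C)c1 | intermediate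
6 | prenyl bromide (1-bromo-3-methylbut-2-ene) | CC(C)=CCBr | starting material
7 | [2-{[N-(propan-2-yl)-N-(trimethylsilyl)carbamoyl]oxy}-4,6-dimethoxy-3-(trimethylsilyl)phenyl]lithium (in flask, step 3) | [Li]c1c(OC)cc(OC)c([Si](C)(C)C)c1OC(=O)N(C(C)C)[Si](C)(C)C | intermediate
8 | [2-{[N-(propan-2-yl)-N-(trimethylsilyl)carbamoyl]oxy}-4,6-dimethoxy-3-(trimethylsilyl)phenyl]copper (in flask, step 3) | [Cu]c1c(OC)cc(OC)c([Si](C)(C)C)c1OC(=O)N(C(C)C)[Si](C)(C)C | intermediate
9 | 3,5-dimethoxy-2-(3-methylbut-2-enyl)-6-(trimethylsilyl)phenyl N-(propan-2-yl)-N-(trimethylsilyl)carbamate (in flask, step 3) | COc1cc(OC)c([Si](C)(C)C)c(OC(=O)N(C(C)C)[Si](C)(C)C)c1CC=C(C)C | intermediate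
10 | 3,5-dimethoxy-2-(3-methylbut-2-enyl)-6-(trimethylsilyl)phenyl N-(propan-2-yl)carbamate | COc1cc(OC)c([Si](C)(C)C)c(OC(=O)NC(C)C)c1CC=C(C)C | intermediate
11 | 3,5-dimethoxy-2-(3-methylbut-2-enyl)-6-(trimethylsilyl)phenol (in flask as its DBU salt, step 4) | COc1cc(OC)c([Si](C)(C)C)c(O)c1CC=C(C)C | intermediate
12 | 3,5-dimethoxy-2-(3-methylbut-2-enyl)-6-(trimethylsilyl)phenyl trifluoromethanesulfonate | COc1cc(OC)c([Si](C)(C)C)c(OS(=O)(=O)C(F)(F)F)c1CC=C(C)C | intermediate
13 | 4'-hydroxyacetophenone | CC(=O)c1ccc(O)cc1 | starting material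
14 | 1-[4-(methoxymethoxy)phenyl]ethanone | CC(=O)c1ccc(OCOC)cc1 | intermediate
15 | methyl 3-[4-(methoxymethoxy)phenyl]-3-oxopropanoate | COCOc1ccc(cc1)C(=O)CC(=O)OC | intermediate
16 | methyl (3S)-3-hydroxy-3-[4-(methoxymethoxy)phenyl]propanoate | O[C@H](c1ccc(OCOC)cc1)CC(=O)OC | intermediate
17 | methyl (3S)-3-[4-(methoxymethoxy)phenyl]-3-(trimethylsilyloxy)propanoate | C[Si](C)(C)O[C@H](c1ccc(OCOC)cc1)CC(=O)OC | intermediate
18 | 3,5-dimethoxy-6-(3-methylbut-2-enyl)benzyne, the C4a≡C8a aryne of ring A (in flask, step 9) | COC1=CC(OC)=C(CC=C(C)C)C#C1 | intermediate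
19 | cesium (1S)-3-methoxy-1-[4-(methoxymethoxy)phenyl]-3-oxopropan-1-olate (in flask, step 9) | [Cs+].[O-][C@H](c1ccc(OCOC)cc1)CC(=O)OC | intermediate
20 | cesium 2,4-dimethoxy-6-{(1S)-3-methoxy-1-[4-(methoxymethoxy)phenyl]-3-oxopropoxy}-5-(3-methylbut-2-enyl)benzen-1-ide, the C4a anion (in flask, step 9) | [Cs+].COc1cc(OC)c(CC=C(C)C)c(O[C@H](c2ccc(OCOC)cc2)CC(=O)OC)[c-]1 | intermediate
21 | (2S)-5,7-dimethoxy-2-[4-(methoxymethoxy)phenyl]-8-(3-methylbut-2-enyl)chroman-4-one | COc1cc(OC)c2c(c1CC=C(C)C)O[C@H](c1ccc(OCOC)cc1)CC2=O | intermediate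
22 | Mundulea flavanone B, (2S)-5-hydroxy-2-(4-hydroxyphenyl)-7-methoxy-8-(3-methylbut-2-enyl)chroman-4-one | COc1cc(O)c2c(c1CC=C(C)C)O[C@H](c1ccc(O)cc1)CC2=O | target

**Totals**

Total step count: 10 (steps 1 to 4 make 12, steps 5 to 8 make 17, steps 9 and 10 join and finish).
Longest linear sequence: 6 steps (1, 2, 3, 4, 9, 10; the other branch, 5, 6, 7, 8, 9, 10, is equally long).

**Steps most likely to fail**

1. Step 9 (the proposed method). The fluoride-freed alkoxide may undergo retro-aldol cleavage or elimination before it meets the aryne. The C4a anion may take a proton (from C3–H2 of its own ester arm or from traces of moisture) before it acylates, which would stop the sequence at an open aryl ether. The C8 prenyl group may erode the preference for O-attack at C8a. Methoxide set free in the flask may also open ring C of the product to the chalcone, which would erode the configuration at C2.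
Fallback with known reactions only, setting out from 12 and 16 and returning at 21. The free alcohol 16 is O-arylated by the aryne from 12 under conditions where the aryl anion is protonated on purpose (CsF, MeCN, rt; aryne insertion into an alcohol O–H). This should give methyl (3S)-3-[3,5-dimethoxy-2-(3-methylbut-2-enyl)phenoxy]-3-[4-(methoxymethoxy)phenyl]propanoate F1. Ester cleavage with Me3SnOH (1,2-dichloroethane, 70 °C), chosen to avoid β-elimination of the aryloxide, gives (3S)-3-[3,5-dimethoxy-2-(3-methylbut-2-enyl)phenoxy]-3-[4-(methoxymethoxy)phenyl]propanoic acid F2. The acid is converted with 1-chloro-N,N,2-trimethylprop-1-en-1-amine (CH2Cl2, 0 °C) into (3S)-3-[3,5-dimethoxy-2-(3-methylbut-2-enyl)phenoxy]-3-[4-(methoxymethoxy)phenyl]propanoyl chloride F3, which is closed by intramolecular Friedel–Crafts acylation (SnCl4, −78 °C). The acylation can only reach C4a, which is activated by three oxygen substituents, and delivers 21.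

2. Step 10. Hydrogen chloride formed in the flask may add across the electron-rich trisubstituted prenyl alkene, or the Lewis acid may start cationic reactions of that alkene, before both ether cleavages are complete.
Fallback setting out from 5 and returning at 22: an allyl group is carried through the Lewis acid step and the trisubstituted alkene is made last. The sequence of step 3 with allyl bromide in place of 6 gives 3,5-dimethoxy-2-(prop-2-enyl)-6-(trimethylsilyl)phenyl N-(propan-2-yl)carbamate F4. The conditions of step 4 give 3,5-dimethoxy-2-(prop-2-enyl)-6-(trimethylsilyl)phenyl trifluoromethanesulfonate F5. Annulation with 17 as in step 9 gives (2S)-5,7-dimethoxy-2-[4-(methoxymethoxy)phenyl]-8-(prop-2-enyl)chroman-4-one F6. BCl3 as in step 10 gives (2S)-5-hydroxy-2-(4-hydroxyphenyl)-7-methoxy-8-(prop-2-enyl)chroman-4-one F7, whose monosubstituted alkene offers no stabilised cation. Cross-metathesis with 2-methylbut-2-ene (second-generation Grubbs catalyst RuCl2(=CHPh)(H2IMes)(PCy3), CH2Cl2, 40 °C) then gives 22.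

3. Step 3. The allyl unit may couple through its tertiary carbon (SN2′) to give the 1,1-dimethylallyl isomer. Lithiation of the hindered, silyl-flanked carbamate may be incomplete. Partial loss of the N–Si bond of crude 5 through adventitious moisture would consume base before the ring is metalated.
Fallback setting out from 1 and returning at 10: the prenyl group is placed by a sigmatropic shift instead of an alkylation. Tsuji–Trost O-alkylation of 1 with methyl 2-methylbut-3-en-2-yl carbonate (Pd(PPh3)4, THF, rt), which should attack the more substituted allyl terminus, gives 1-[(2-methylbut-3-en-2-yl)oxy]-3,5-dimethoxybenzene F8. Aromatic Claisen rearrangement (N,N-diethylaniline, 150 °C) can only deliver a 3-methylbut-2-enyl group to one of the two equivalent ortho carbons and gives 3,5-dimethoxy-2-(3-methylbut-2-enyl)phenol F9. Carbamate formation as in step 1 gives 3,5-dimethoxy-2-(3-methylbut-2-enyl)phenyl N-(propan-2-yl)carbamate F10. In situ N-silylation, lithiation and TMSCl trapping as in step 2, here ended by the aqueous NH4Cl work-up of step 3, should then give 10 by way of 9; the ring C–H between carbamate and methoxy should be removed faster than the lateral CH2 at −78 °C.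

**Further compounds**

F1 | step 9 | methyl (3S)-3-[3,5-dimethoxy-2-(3-methylbut-2-enyl)phenoxy]-3-[4-(methoxymethoxy)phenyl]propanoate | COc1cc(OC)c(CC=C(C)C)c(O[C@H](c2ccc(OCOC)cc2)CC(=O)OC)c1
F2 | step 9 | (3S)-3-[3,5-dimethoxy-2-(3-methylbut-2-enyl)phenoxy]-3-[4-(methoxymethoxy)phenyl]propanoic acid | COc1cc(OC)c(CC=C(C)C)c(O[C@H](c2ccc(OCOC)cc2)CC(=O)O)c1
F3 | step 9 | (3S)-3-[3,5-dimethoxy-2-(3-methylbut-2-enyl)phenoxy]-3-[4-(methoxymethoxy)phenyl]propanoyl chloride | COc1cc(OC)c(CC=C(C)C)c(O[C@H](c2ccc(OCOC)cc2)CC(=O)Cl)c1
F4 | step 10 | 3,5-dimethoxy-2-(prop-2-enyl)-6-(trimethylsilyl)phenyl N-(propan-2-yl)carbamate | COc1cc(OC)c([Si](C)(C)C)c(OC(=O)NC(C)C)c1CC=C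
F5 | step 10 | 3,5-dimethoxy-2-(prop-2-enyl)-6-(trimethylsilyl)phenyl trifluoromethanesulfonate | COc1cc(OC)c([Si](C)(C)C)c(OS(=O)(=O)C(F)(F)F)c1CC=C
F6 | step 10 | (2S)-5,7-dimethoxy-2-[4-(methoxymethoxy)phenyl]-8-(prop-2-enyl)chroman-4-one | COc1cc(OC)c2c(c1CC=C)O[C@H](c1ccc(OCOC)cc1)CC2=O
F7 | step 10 | (2S)-5-hydroxy-2-(4-hydroxyphenyl)-7-methoxy-8-(prop-2-enyl)chroman-4-one | COc1cc(O)c2c(c1CC=C)O[C@H](c1ccc(O)cc1)CC2=O
F8 | step 3 | 1-[(2-methylbut-3-en-2-yl)oxy]-3,5-dimethoxybenzene | COc1cc(OC)cc(OC(C)(C)C=C)c1
F9 | step 3 | 3,5-dimethoxy-2-(3-methylbut-2-enyl)phenol | COc1cc(OC)c(CC=C(C)C)c(O)c1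
F10 | step 3 | 3,5-dimethoxy-2-(3-methylbut-2-enyl)phenyl N-(propan-2-yl)carbamate | COc1cc(OC)c(CC=C(C)C)c(OC(=O)NC(C)C)c1
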